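I read theta at 15 h, so I want two things: where it stops, and how near that stop it stands by then. Larch is its neighbour, with the same racemate and solid reagent, but 0.2 mol% of catalyst against 0.13 mol% and 0 °C against −5 °C. Larch's left-handed product levels near 26%, with 23% left-handed substrate still standing.

all flasks: left-handed substrate 0.050 M; right-handed substrate 0.050 M
- larch: solid reagent 1.2 equiv; free catalyst 0.13 mol%; temperature −5 °C; run made earlier
- ash: solid reagent 1.2 equiv; free catalyst 0.3 mol%; temperature 20 °C; run made earlier
- gamma: solid reagent 1.20 equiv; free catalyst 0.2 mol%; temperature 20 °C; time 15 h
- zeta: solid reagent 1.20 equiv; free catalyst 0.2 mol%; temperature 40 °C; time 15 h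
- theta: solid reagent 1.20 equiv; free catalyst 0.2 mol%; temperature 0 °C; time 15 h
- epsilon: solid reagent 1.20 equiv; free catalyst 0.2 mol%; at 0 °C until 3.0 h, from then on at 40 °C; time 15 h

| run | time / h | left-handed product / % | left-handed substrate / % |
|---|---|---|---|
| larch | 5.00 | 2 | 46 |
| larch | 10.0 | 8 | 40 |
| larch | 30.0 | 22 | 25 |
| larch | 72.0 | 26 | 23 |
| ash | 5.00 | 2 | 50 |
| ash | 10.0 | 0 | 50 |
| ash | 15.0 | 0 | 49 |
| ash | 20.0 | 0 | 49 |

(each reading ± 1.5 percentage points)

- the flask that comes out highest in amount of left-handed product, in percent of the left-handed substrate and right-handed substrate together charged, or "all alike" when all lie within 1.5 percentage points (gamma / zeta / theta / epsilon / all alike)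
- left-handed product at the end, in percent of the left-handed substrate and right-handed substrate together charged, gamma
- left-handed product at the end, in percent of the left-handed substrate and right-handed substrate together charged, zeta
- left-handed product at the end, in percent of the left-handed substrate and right-handed substrate together charged, theta
- left-handed product at the end, in percent of the left-handed substrate and right-handed substrate together charged, epsilon

- free catalyst is single-handed; left-handed substrate and right-handed substrate are mirror images of each other, charged as a racemate, each of them at the stated concentration
- as a solid, counted per litre of solution: solid reagent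
- at the start none of the solid reagent is in solution

I assume that left-handed substrate falls at a fractional rate proportional to free catalyst, at one mean level of dissolved reagent (pseudo-first-order), and that free catalyst decays first-order. Integrating, the logarithm of substrate charged over substrate left at the stop equals a rate constant times loading times catalyst lifetime. Larch's last reading puts this logarithm at 0.777; I call it the reach.

Ash's last reading stands 1 percentage point below its charge of left-handed substrate, against a scatter of 1.5 points, so its reach of 0.0202 is rough. Per unit of loading, larch's reach reads 88.7 times ash's, and that ratio is just as rough. Spread evenly in the logarithm over temperature, theta's warming from larch costs a factor 2.45, while its loading gains 1.54. So I reckon theta's reach at 0.487, a stop at 19.3% left-handed product.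

If that factor sits in the lifetime, theta's 15 h counts like 36.8 h in larch, later than larch's reading at 30.0 h. I take larch's share at that reading, 84.6%, and reckon 16.3% for theta. Gamma, at ash's temperature, gets ash's reach scaled to its loading, 0.0135.

The forecast names theta, with gamma 0.5%, zeta 0.3%, theta 15% and epsilon 2%, on the ground that “the catalyst dies while the solid slowly dissolves”. For theta my reckoning of 16.3% stands above the forecast's number.

The flasks give gamma 0.712%, zeta 0.0144%, theta 15.7% and epsilon 3.25%, so theta comes out highest and the forecast held.

    coupling partner + free catalyst + left-handed substrate → free catalyst + left-handed product (k = 850 M⁻² min⁻¹, Ea = 39.0 kJ mol⁻¹)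
    coupling partner + free catalyst + right-handed substrate → free catalyst + right-handed product (k = 450 M⁻² min⁻¹, Ea = 37.0 kJ mol⁻¹)
    free catalyst → spent catalyst (k = 0.00190 min⁻¹, Ea = 97.0 kJ mol⁻¹)
    solid reagent ⇌ coupling partner, rate k4*(cs4 - [coupling partner]) while solid is left; crystals form when [coupling partner] > cs4 (solubility = 37.0 mM, k = 0.00210 min⁻¹)
    (constants at 0 °C)

At 6.13 h theta's free catalyst has a half-life of 6.1 h by its decay, shorter than the 23 h of left-handed substrate by its coupling step. At 15.0 h theta holds 18.1% of its catalyst charge as free catalyst and 69% of its charged left-handed substrate, beside 9.03% right-handed product. Left until 150 h, theta gives 22.0%, a reach of 0.580, against my 0.487. Gamma's result is a reach of 0.0143, against my 0.0135.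

The data stem from a simulated flask for an exercise.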